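**Retrosynthetic overview**

- Ring C (the dihydropyranone) is made last, by acid cyclodehydration of a δ-hydroxy-β-diketone. That diketone comes from an aldol/oxidation joining aldehyde 18 to the (S)-silyloxy methyl ketone 21.
- Ring B (the 4-pyranone of the chromone) is cut at C8a–O1, C4a–C4 and O1–C2, giving an aryne from silylaryl triflate 11 plus but-2-ynoic acid 12.
- The feature used: chromone C8a (bearing O1) and C4a (bearing the C4 acyl carbon) are adjacent carbons of ring A. C4a has the C5 oxygen as neighbour and C8a has C8–H, which is the substitution pattern of a 3-alkoxybenzyne.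
- Triflate 11 comes from the symmetric phenol 7 (bromination, retro-Brook shift, triflation). Phenol 7 comes from a Negishi coupling of a chiral-pool alkylzinc with 2-bromo-1,3-dimethoxybenzene, then C–H borylation/oxidation.
- Ring order: ring A is bought, ring B forms in step 7, ring C in step 15. The side-chain (R)-centre comes from bromo alcohol 1 and the ring (S)-centre from pentenol 19.

Key step: step 7

Remark: alcohols 1 and 19 are taken as commercial single enantiomers. The side-chain centre keeps one spatial arrangement from 1 to 26; its descriptor changes from S (1, 2, 4) to R (5 onward) only because CH2Br and CH2Zn outrank CH2O while CH2Ar does not.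

**Route**

Step 1
Reactants: 1 (S)-3-bromo-2-methylpropan-1-ol
Product: 2 (S)-(3-bromo-2-methylpropoxy)triisopropylsilane
Conditions: TIPSCl, imidazole, DMF, 0 → 23 °C
Reagents that add atoms: chlorotriisopropylsilane, CC(C)[Si](Cl)(C(C)C)C(C)C
Why: Imidazole-promoted O-silylation of a primary alcohol leaves the stereocentre untouched, and the bulky silyl ether is chosen to survive the organolithium, triflic anhydride and fluoride used later.

Step 2
Reactants: 2 (S)-(3-bromo-2-methylpropoxy)triisopropylsilane; 3 2-bromo-1,3-dimethoxybenzene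
Product: 5 (R)-[3-(2,6-dimethoxyphenyl)-2-methylpropoxy]triisopropylsilane, via alkylzinc bromide 4 (not isolated)
Conditions: Zn dust, I2 (cat.), DMA, 80 °C; then 3, Pd(OAc)2 (2 mol %), SPhos (4 mol %), THF, 60 °C
Reagents that add atoms: none
Why: Zinc insertion into the primary C–Br bond followed by Negishi coupling should work because the dialkylbiarylphosphine ligand allows oxidative addition to the di-ortho-substituted electron-rich bromide and fast reductive elimination, so the β-stereocentre is carried through unchanged.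

Step 3
Reactants: 5 (R)-[3-(2,6-dimethoxyphenyl)-2-methylpropoxy]triisopropylsilane
Product: 7 3,5-dimethoxy-4-[(R)-2-methyl-3-(triisopropylsilyloxy)propyl]phenol, via aryl pinacol boronate 6 (not isolated)
Conditions: [Ir(OMe)(cod)]2 (1.5 mol %), dtbpy (3 mol %), B2pin2 (0.7 equiv), THF, 80 °C; then 30% aq. H2O2, 2 M NaOH, 0 °C
Reagents that add atoms: hydrogen peroxide, OO
Why: Iridium-catalysed aromatic C–H borylation is sterically controlled and should go to the only C–H with no ortho substituent (para to the alkyl chain), and alkaline peroxide oxidation of the C–B bond then gives the symmetric phenol.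

Step 4
Reactants: 7 3,5-dimethoxy-4-[(R)-2-methyl-3-(triisopropylsilyloxy)propyl]phenol
Product: 8 2-bromo-3,5-dimethoxy-4-[(R)-2-methyl-3-(triisopropylsilyloxy)propyl]phenol
Conditions: NBS (1.0 equiv), CH2Cl2, −78 → −20 °C
Reagents that add atoms: N-bromosuccinimide, O=C1CCC(=O)N1Br
Why: Electrophilic aromatic bromination ortho to the phenol has no regiochemical issue because the two free ring positions are equivalent by symmetry, so only the degree of bromination must be held by one equivalent of reagent at low temperature.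

Step 5
Reactants: 8 2-bromo-3,5-dimethoxy-4-[(R)-2-methyl-3-(triisopropylsilyloxy)propyl]phenol
Product: 9 [2-bromo-3,5-dimethoxy-4-[(R)-2-methyl-3-(triisopropylsilyloxy)propyl]phenoxy]trimethylsilane
Conditions: HMDS, THF, 70 °C; evaporate
Reagents that add atoms: hexamethyldisilazane, C[Si](C)(C)N[Si](C)(C)C
Why: O-silylation of the phenol with HMDS releases only ammonia and gives the aryl silyl ether needed for the silyl migration.

Step 6
Reactants: 9 [2-bromo-3,5-dimethoxy-4-[(R)-2-methyl-3-(triisopropylsilyloxy)propyl]phenoxy]trimethylsilane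
Product: 11 3,5-dimethoxy-4-[(R)-2-methyl-3-(triisopropylsilyloxy)propyl]-2-(trimethylsilyl)phenyl trifluoromethanesulfonate, via lithium phenoxide 10 (not isolated)
Conditions: n-BuLi, THF, −78 °C; then Tf2O, −78 → 0 °C
Reagents that add atoms: trifluoromethanesulfonic anhydride, O=S(=O)(OS(=O)(=O)C(F)(F)F)C(F)(F)F
Why: Bromine–lithium exchange gives an aryllithium that takes the trimethylsilyl group from the neighbouring oxygen (retro-Brook 1,3 O-to-C shift), and the resulting phenoxide is trapped as the triflate, which is the standard assembly of a 2-silylaryl triflate.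

Step 7
Reactants: 11 3,5-dimethoxy-4-[(R)-2-methyl-3-(triisopropylsilyloxy)propyl]-2-(trimethylsilyl)phenyl trifluoromethanesulfonate; 12 but-2-ynoic acid
Product: 15 5,7-dimethoxy-2-methyl-6-[(R)-2-methyl-3-(triisopropylsilyloxy)propyl]-4H-chromen-4-one, via aryne 13 (not isolated), via hydroxyaryl ynone 14 (not isolated)
Conditions: 12 (1.2 equiv), CsF (4 equiv), THF, 125 °C, sealed tube
Reagents that add atoms: none
Why: Fluoride removes the trimethylsilyl group and the ortho triflate leaves, giving aryne 13 across C4a/C8a; the but-2-ynoate oxygen adds to C8a, the aryne carbon remote from the flanking methoxy group, because that methoxy group inductively stabilises the developing aryl anion at the adjacent carbon C4a. The C4a anion then attacks its own ester carbonyl through a four-membered alkoxide that collapses with C–O cleavage (anionic Fries-type 1,3 O-to-C acyl shift), so the net result is insertion of the aryne into the acid C–O bond to give ortho-hydroxyaryl ynone 14 with the C8a–O1 and C4a–C4 bonds in place. The phenoxide of 14 closes ring B by 6-endo-dig oxa-Michael addition to the ynone β-carbon (O1–C2), and the resulting allenolate is protonated at C3 by the HF formed from the acid proton. This is the known fluoride-induced aryne/carboxylic acid C–O insertion that gives ortho-hydroxyaryl ketones and, with alk-2-ynoic acids, arene-fused 4-pyranones. No stereocentre is formed and the remote (R)-centre is not touched; the step needs acyl transfer to outrun protonation of the aryl anion, which the high temperature and the sparingly soluble CsF/THF medium favour, and 6-endo over 5-exo closure, which the electrophilic β-carbon of the ynone secures.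

Step 8
Reactants: 15 5,7-dimethoxy-2-methyl-6-[(R)-2-methyl-3-(triisopropylsilyloxy)propyl]-4H-chromen-4-one
Product: 16 5-hydroxy-7-methoxy-2-methyl-6-[(R)-2-methyl-3-(triisopropylsilyloxy)propyl]-4H-chromen-4-one
Conditions: BCl3 (1.5 equiv), CH2Cl2, −78 → −20 °C; then H2O
Reagents that add atoms: none
Why: In this chelation-controlled Lewis-acid demethylation boron binds between the C4 carbonyl and the peri C5 methoxy oxygen, so chloride should remove only that methyl group and leave the unassisted C7 ether; any silyl ether lost here converges on 17 in step 9.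

Step 9
Reactants: 16 5-hydroxy-7-methoxy-2-methyl-6-[(R)-2-methyl-3-(triisopropylsilyloxy)propyl]-4H-chromen-4-one
Product: 17 5-hydroxy-6-[(R)-3-hydroxy-2-methylpropyl]-7-methoxy-2-methyl-4H-chromen-4-one
Conditions: HF·pyridine, THF, 0 → 23 °C
Reagents that add atoms: none
Why: Fluoride cleavage of the primary silyl ether under mildly acidic conditions should leave the chromone and the hydrogen-bonded phenol untouched.

Step 10
Reactants: 17 5-hydroxy-6-[(R)-3-hydroxy-2-methylpropyl]-7-methoxy-2-methyl-4H-chromen-4-one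
Product: 18 (R)-3-(5-hydroxy-7-methoxy-2-methyl-4-oxo-4H-chromen-6-yl)-2-methylpropanal
Conditions: Dess–Martin periodinane, pyridine, CH2Cl2, 0 °C
Reagents that add atoms: none
Why: Dess–Martin oxidation under pyridine buffer should give the α-branched aldehyde without epimerisation, the C5 hydroxyl being held in a hydrogen bond to the C4 carbonyl and therefore unreactive.

Step 11
Reactants: 19 (S)-pent-4-en-2-ol
Product: 20 (S)-tert-butyldimethyl(pent-4-en-2-yloxy)silane
Conditions: TBSCl, imidazole, DMF, 23 °C
Reagents that add atoms: tert-butylchlorodimethylsilane, CC(C)(C)[Si](C)(C)Cl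
Why: Standard imidazole-promoted silylation of a secondary alcohol with no bond change at the carbinol centre.

Step 12
Reactants: 20 (S)-tert-butyldimethyl(pent-4-en-2-yloxy)silane
Product: 21 (S)-4-(tert-butyldimethylsilyloxy)pentan-2-one
Conditions: PdCl2 (10 mol %), CuCl (30 mol %), O2 (1 atm), DMF/H2O 7:1, 23 °C
Reagents that add atoms: water, O
Why: Tsuji–Wacker oxidation of the terminal alkene with Markovnikov delivery of water should give the methyl ketone, with O2 as terminal oxidant and the silyloxy stereocentre untouched.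

Step 13
Reactants: 18 (R)-3-(5-hydroxy-7-methoxy-2-methyl-4-oxo-4H-chromen-6-yl)-2-methylpropanal; 21 (S)-4-(tert-butyldimethylsilyloxy)pentan-2-one
Product: 23 6-[(2R,7S)-7-(tert-butyldimethylsilyloxy)-3-hydroxy-2-methyl-5-oxooctyl]-5-hydroxy-7-methoxy-2-methyl-4H-chromen-4-one (mixture of C3 carbinol epimers), via lithium enolate 22 (not isolated)
Conditions: 21 (2.5 equiv), LiN(i-Pr)2 (2.4 equiv), THF, −78 °C; then 18, −78 °C; AcOH quench at −78 °C
Reagents that add atoms: none
Why: In this kinetic aldol addition the amide base deprotonates the methyl side of 21 and the aldehyde is far more electrophilic than the chromone, one equivalent of enolate being spent on the phenol; the new carbinol centre need not be controlled because step 14 oxidises it.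

Step 14
Reactants: 23 6-[(2R,7S)-7-(tert-butyldimethylsilyloxy)-3-hydroxy-2-methyl-5-oxooctyl]-5-hydroxy-7-methoxy-2-methyl-4H-chromen-4-one
Product: 24 (2R,7S)-7-(tert-butyldimethylsilyloxy)-1-(5-hydroxy-7-methoxy-2-methyl-4-oxo-4H-chromen-6-yl)-2-methyloctane-3,5-dione
Conditions: Dess–Martin periodinane, pyridine, CH2Cl2, 0 → 23 °C
Reagents that add atoms: none
Why: Dess–Martin oxidation of a β-hydroxy ketone to the 1,3-diketone is non-basic, and the diketone enolises between its carbonyls and not toward the (R)-centre, so that centre should hold.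

Step 15
Reactants: 24 (2R,7S)-7-(tert-butyldimethylsilyloxy)-1-(5-hydroxy-7-methoxy-2-methyl-4-oxo-4H-chromen-6-yl)-2-methyloctane-3,5-dione
Product: 26 5-hydroxy-7-methoxy-2-methyl-6-[(R)-2-[(S)-6-methyl-4-oxo-5,6-dihydro-4H-pyran-2-yl]propyl]-4H-chromen-4-one (target), via hydroxy diketone 25 (not isolated)
Conditions: 48% aq. HF, MeCN, 0 → 23 °C; then TFA, same flask, 23 °C
Reagents that add atoms: none
Why: Desilylation frees the C7 hydroxyl, which adds to the C3 carbonyl (six-membered hemiketal), and acid-catalysed dehydration gives the vinylogous ester of ring C; both stereocentres are retained because the carbinol oxygen is the nucleophile and no bond at either centre is broken.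

**Compound list**

1 | (S)-3-bromo-2-methylpropan-1-ol | BrC[C@@H](C)CO | starting material
2 | (S)-(3-bromo-2-methylpropoxy)triisopropylsilane | BrC[C@@H](C)CO[Si](C(C)C)(C(C)C)C(C)C | intermediate
3 | 2-bromo-1,3-dimethoxybenzene | COc1cccc(OC)c1Br | starting material
4 | [(S)-2-methyl-3-(triisopropylsilyloxy)propyl]zinc bromide | Br[Zn]C[C@@H](C)CO[Si](C(C)C)(C(C)C)C(C)C | intermediate
5 | (R)-[3-(2,6-dimethoxyphenyl)-2-methylpropoxy]triisopropylsilane | COc1cccc(OC)c1C[C@@H](C)CO[Si](C(C)C)(C(C)C)C(C)C | intermediate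
6 | 2-[3,5-dimethoxy-4-[(R)-2-methyl-3-(triisopropylsilyloxy)propyl]phenyl]-4,4,5,5-tetramethyl-1,3,2-dioxaborolane | COc1cc(B2OC(C)(C)C(C)(C)O2)cc(OC)c1C[C@@H](C)CO[Si](C(C)C)(C(C)C)C(C)C | intermediate
7 | 3,5-dimethoxy-4-[(R)-2-methyl-3-(triisopropylsilyloxy)propyl]phenol | COc1cc(O)cc(OC)c1C[C@@H](C)CO[Si](C(C)C)(C(C)C)C(C)C | intermediate
8 | 2-bromo-3,5-dimethoxy-4-[(R)-2-methyl-3-(triisopropylsilyloxy)propyl]phenol | COc1cc(O)c(Br)c(OC)c1C[C@@H](C)CO[Si](C(C)C)(C(C)C)C(C)C | intermediate
9 | [2-bromo-3,5-dimethoxy-4-[(R)-2-methyl-3-(triisopropylsilyloxy)propyl]phenoxy]trimethylsilane | COc1cc(O[Si](C)(C)C)c(Br)c(OC)c1C[C@@H](C)CO[Si](C(C)C)(C(C)C)C(C)C | intermediate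
10 | lithium 3,5-dimethoxy-4-[(R)-2-methyl-3-(triisopropylsilyloxy)propyl]-2-(trimethylsilyl)phenoxide | COc1cc([O-])c([Si](C)(C)C)c(OC)c1C[C@@H](C)CO[Si](C(C)C)(C(C)C)C(C)C.[Li+] | intermediate
11 | 3,5-dimethoxy-4-[(R)-2-methyl-3-(triisopropylsilyloxy)propyl]-2-(trimethylsilyl)phenyl trifluoromethanesulfonate | COc1cc(OS(=O)(=O)C(F)(F)F)c([Si](C)(C)C)c(OC)c1C[C@@H](C)CO[Si](C(C)C)(C(C)C)C(C)C | intermediate
12 | but-2-ynoic acid | CC#CC(=O)O | starting material
13 | 3,5-dimethoxy-4-[(R)-2-methyl-3-(triisopropylsilyloxy)propyl]-1,2-didehydrobenzene | COC1=CC#CC(OC)=C1C[C@@H](C)CO[Si](C(C)C)(C(C)C)C(C)C | intermediate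
14 | 1-[6-hydroxy-2,4-dimethoxy-3-[(R)-2-methyl-3-(triisopropylsilyloxy)propyl]phenyl]but-2-yn-1-one | COc1cc(O)c(C(=O)C#CC)c(OC)c1C[C@@H](C)CO[Si](C(C)C)(C(C)C)C(C)C | intermediate
15 | 5,7-dimethoxy-2-methyl-6-[(R)-2-methyl-3-(triisopropylsilyloxy)propyl]-4H-chromen-4-one | COc1cc2oc(C)cc(=O)c2c(OC)c1C[C@@H](C)CO[Si](C(C)C)(C(C)C)C(C)C | intermediate
16 | 5-hydroxy-7-methoxy-2-methyl-6-[(R)-2-methyl-3-(triisopropylsilyloxy)propyl]-4H-chromen-4-one | COc1cc2oc(C)cc(=O)c2c(O)c1C[C@@H](C)CO[Si](C(C)C)(C(C)C)C(C)C | intermediate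
17 | 5-hydroxy-6-[(R)-3-hydroxy-2-methylpropyl]-7-methoxy-2-methyl-4H-chromen-4-one | COc1cc2oc(C)cc(=O)c2c(O)c1C[C@@H](C)CO | intermediate
18 | (R)-3-(5-hydroxy-7-methoxy-2-methyl-4-oxo-4H-chromen-6-yl)-2-methylpropanal | COc1cc2oc(C)cc(=O)c2c(O)c1C[C@@H](C)C=O | intermediate
19 | (S)-pent-4-en-2-ol | C=CC[C@H](C)O | starting material
20 | (S)-tert-butyldimethyl(pent-4-en-2-yloxy)silane | C=CC[C@H](C)O[Si](C)(C)C(C)(C)C | intermediate
21 | (S)-4-(tert-butyldimethylsilyloxy)pentan-2-one | CC(=O)C[C@H](C)O[Si](C)(C)C(C)(C)C | intermediate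
22 | lithium (S)-4-(tert-butyldimethylsilyloxy)pent-1-en-2-olate | [Li+].[O-]C(=C)C[C@H](C)O[Si](C)(C)C(C)(C)C | intermediate
23 | 6-[(2R,7S)-7-(tert-butyldimethylsilyloxy)-3-hydroxy-2-methyl-5-oxooctyl]-5-hydroxy-7-methoxy-2-methyl-4H-chromen-4-one (C3 epimers) | COc1cc2oc(C)cc(=O)c2c(O)c1C[C@@H](C)C(O)CC(=O)C[C@H](C)O[Si](C)(C)C(C)(C)C | intermediate
24 | (2R,7S)-7-(tert-butyldimethylsilyloxy)-1-(5-hydroxy-7-methoxy-2-methyl-4-oxo-4H-chromen-6-yl)-2-methyloctane-3,5-dione | COc1cc2oc(C)cc(=O)c2c(O)c1C[C@@H](C)C(=O)CC(=O)C[C@H](C)O[Si](C)(C)C(C)(C)C | intermediate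
25 | (2R,7S)-7-hydroxy-1-(5-hydroxy-7-methoxy-2-methyl-4-oxo-4H-chromen-6-yl)-2-methyloctane-3,5-dione | COc1cc2oc(C)cc(=O)c2c(O)c1C[C@@H](C)C(=O)CC(=O)C[C@H](C)O | intermediate
26 | 5-hydroxy-7-methoxy-2-methyl-6-[(R)-2-[(S)-6-methyl-4-oxo-5,6-dihydro-4H-pyran-2-yl]propyl]-4H-chromen-4-one | COc1cc2oc(C)cc(=O)c2c(O)c1C[C@@H](C)C1=CC(=O)C[C@H](C)O1 | target

**Totals**

Total step count: 15. Longest linear sequence: 13 steps (steps 1–10 and 13–15); steps 11–12 form the two-step side branch to ketone 21.

**Steps most likely to fail**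

1. Step 7 (key step). Three processes may go wrong. The C4a aryl anion may be protonated before the acyl group transfers, stopping at the aryl but-2-ynoate. Fluoride at 125 °C may cleave the triisopropylsilyl ether, after which the freed alcohol would add to the aryne. The phenoxide may close 5-exo instead of 6-endo. The fallback sets out from bromophenol 8 and builds the same ynone by organolithium acylation. Phenol 8 is capped with chloromethyl methyl ether and i-Pr2NEt to give [(R)-3-[3-bromo-2,6-dimethoxy-4-(methoxymethoxy)phenyl]-2-methylpropoxy]triisopropylsilane F1. Acid 12 is converted with N,O-dimethylhydroxylamine hydrochloride and a carbodiimide into N-methoxy-N-methylbut-2-ynamide F2. Bromine–lithium exchange on F1 (n-BuLi, THF, −78 °C) and addition of the aryllithium to F2 should give 1-[2,4-dimethoxy-6-(methoxymethoxy)-3-[(R)-2-methyl-3-(triisopropylsilyloxy)propyl]phenyl]but-2-yn-1-one F3. Brief HCl in MeOH removes the acetal to give hydroxyaryl ynone 14, and Et2NH in EtOH closes it 6-endo through the enaminone to chromone 15, where the route resumes.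

2. Step 13. The basic lithium enolate may take a proton from the chelated phenol or from the α-position of aldehyde 18. That would stall the addition, allow enolate equilibration with β-elimination of silanolate, or erode the (R)-centre. The fallback sets out from ketone 21 and aldehyde 18 and replaces the metal enolate by a neutral nucleophile under Lewis-acid activation. Ketone 21 is trapped as its kinetic enol ether (LiN(i-Pr)2, Me3SiCl, THF, −78 °C) to give (S)-4-(tert-butyldimethylsilyloxy)-2-(trimethylsilyloxy)pent-1-ene F4. F4 is then added to 18 with BF3·OEt2 in CH2Cl2 at −78 °C (Mukaiyama aldol), which should give aldol 23, where the route resumes.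

3. Step 4. The doubly activated ring may brominate twice, or the electron-rich phenol may be oxidised by the brominating agent. The fallback sets out from phenol 7 and installs the silyl group by directed ortho-metalation instead of halogenation. Isopropyl isocyanate and Et3N give 3,5-dimethoxy-4-[(R)-2-methyl-3-(triisopropylsilyloxy)propyl]phenyl N-isopropylcarbamate F5. In-situ N-silylation (Me3SiOTf, TMEDA), lithiation with n-BuLi/TMEDA at −78 °C at the position between the carbamate and methoxy oxygens, and Me3SiCl quench give 3,5-dimethoxy-4-[(R)-2-methyl-3-(triisopropylsilyloxy)propyl]-2-(trimethylsilyl)phenyl N-isopropylcarbamate F6. DBU and Et2NH in MeCN at 40 °C release the phenoxide, which PhNTf2 converts into triflate 11, where the route resumes.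

**Further compounds**

F1 | step 7 | [(R)-3-[3-bromo-2,6-dimethoxy-4-(methoxymethoxy)phenyl]-2-methylpropoxy]triisopropylsilane | COCOc1cc(OC)c(C[C@@H](C)CO[Si](C(C)C)(C(C)C)C(C)C)c(OC)c1Br
F2 | step 7 | N-methoxy-N-methylbut-2-ynamide | CC#CC(=O)N(C)OC
F3 | step 7 | 1-[2,4-dimethoxy-6-(methoxymethoxy)-3-[(R)-2-methyl-3-(triisopropylsilyloxy)propyl]phenyl]but-2-yn-1-one | COCOc1cc(OC)c(C[C@@H](C)CO[Si](C(C)C)(C(C)C)C(C)C)c(OC)c1C(=O)C#CC
F4 | step 13 | (S)-4-(tert-butyldimethylsilyloxy)-2-(trimethylsilyloxy)pent-1-ene | C=C(O[Si](C)(C)C)C[C@H](C)O[Si](C)(C)C(C)(C)C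
F5 | step 4 | 3,5-dimethoxy-4-[(R)-2-methyl-3-(triisopropylsilyloxy)propyl]phenyl N-isopropylcarbamate | COc1cc(OC(=O)NC(C)C)cc(OC)c1C[C@@H](C)CO[Si](C(C)C)(C(C)C)C(C)C
F6 | step 4 | 3,5-dimethoxy-4-[(R)-2-methyl-3-(triisopropylsilyloxy)propyl]-2-(trimethylsilyl)phenyl N-isopropylcarbamate | COc1cc(OC(=O)NC(C)C)c([Si](C)(C)C)c(OC)c1C[C@@H](C)CO[Si](C(C)C)(C(C)C)C(C)C
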